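Locants follow coumarin numbering: unprimed for the 7-hydroxycoumarin (benzene ring A), primed for the 6',7'-dihydroxycoumarin (benzene ring B).
Retrosynthesis: both pyranones are cut first (C4–C4a/O1–C2 and C4'–C4a'/O1'–C2'), then ring A at C7–C8, C8a–C4a and C6–C7, then the enol ether bond to O5'.
Enabling feature: on ring A, C7–OH and the C8a oxygen are meta across C8–H and the C6 aryloxy group is ortho to C7–OH. C7, C4a, C5 and C6 can therefore come from a 4-aryloxy vinylketene that already carries the ether oxygen, and C8 and C8a from a siloxyalkyne.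
Forward: ring B arene from 5-bromoveratraldehyde (Dakin, silylation, Br to OH, ortho-formylation at C4a', acetal), oxa-Michael addition to butynone, diazo transfer, photochemical benzannulation to ring A. One-pot desilylation/acetal hydrolysis follows, then Wittig lactonisation (pyranone B), propiolate annulation (pyranone A) and demethylation.
Stereochemistry: the target has no stereocentre; the E enol ether of the diazo enone is set thermodynamically in the oxa-Michael step and is consumed in ring A.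

Key step: step 9

Remark: the parent lithium acetylide is assumed to accept oxygen from lithium tert-butyl peroxide as substituted lithium acetylides do.

Step 1
Reactants: 1 5-bromoveratraldehyde (3-bromo-4,5-dimethoxybenzaldehyde)
Product: 3 3-bromo-4,5-dimethoxyphenol, via aryl formate 2 (not isolated)
Conditions: mCPBA, CH2Cl2, rt; then K2CO3 (cat.), MeOH, rt
Reagents that add atoms: meta-chloroperoxybenzoic acid, OOC(=O)c1cccc(Cl)c1
Why: A Dakin-type oxidation, in which Baeyer–Villiger migration of the aryl group (favoured by the para methoxy group) gives formate 2 and base-catalysed methanolysis frees the phenol, should turn the formyl carbon into the future C8a' hydroxyl.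

Step 2
Reactants: 3 3-bromo-4,5-dimethoxyphenol
Product: 4 (3-bromo-4,5-dimethoxyphenoxy)tri(propan-2-yl)silane
Conditions: i-Pr3SiCl, imidazole, DMF, rt
Reagents that add atoms: chlorotri(propan-2-yl)silane, CC(C)[Si](Cl)(C(C)C)C(C)C
Why: Imidazole-promoted O-silylation should give an aryl silyl ether that withstands n-BuLi, MgCl2/Et3N, amide base and light and that fluoride later removes together with the silyl ether introduced at C8a in the key step.

Step 3
Reactants: 4 (3-bromo-4,5-dimethoxyphenoxy)tri(propan-2-yl)silane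
Product: 7 2,3-dimethoxy-5-[(triisopropylsilyl)oxy]phenol, via aryllithium 5 (not isolated), via dimethyl arylboronate 6 (not isolated)
Conditions: n-BuLi, THF, −78 °C; B(OMe)3, −78 °C → rt; AcOH, 30% H2O2, 0 °C → rt
Reagents that add atoms: n-butyllithium, [Li]CCCC (lithium of 5 only); trimethyl borate, COB(OC)OC (boron of 6 only); hydrogen peroxide, OO
Why: Bromine–lithium exchange, borylation of 5 and oxidation of boronate 6 (ipso-hydroxylation by aryl migration from boron to oxygen) should convert C–Br into the C5' hydroxyl without the hot aqueous KOH of a catalytic hydroxylation, which the silyl ether would not survive.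

Step 4
Reactants: 7 2,3-dimethoxy-5-[(triisopropylsilyl)oxy]phenol
Product: 8 2-hydroxy-3,4-dimethoxy-6-[(triisopropylsilyl)oxy]benzaldehyde
Conditions: MgCl2, Et3N, (CH2O)n, MeCN, reflux
Reagents that add atoms: formaldehyde (as paraformaldehyde), C=O
Why: In the Casnati–Skattebøl ortho-formylation the ArOMgCl phenoxide delivers formaldehyde only to a free position ortho to its oxygen and a second formaldehyde oxidises the benzylic alkoxide, so the formyl group can enter only at C4a' (the other ortho position carries OMe), which fixes the regiochemistry of pyranone B.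

Step 5
Reactants: 8 2-hydroxy-3,4-dimethoxy-6-[(triisopropylsilyl)oxy]benzaldehyde
Product: 9 2-(1,3-dioxolan-2-yl)-5,6-dimethoxy-3-[(triisopropylsilyl)oxy]phenol
Conditions: HOCH2CH2OH, PPTS (cat.), benzene, reflux (Dean–Stark)
Reagents that add atoms: ethane-1,2-diol, OCCO
Why: Acid-catalysed acetalisation with azeotropic removal of water should mask the aldehyde as a dioxolane, which is needed because a free ortho-formyl group would trap the vinyl anion of step 6 (chromene formation), react with LiN(SiMe3)2 in step 7 and be photoactive in step 9.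

Step 6
Reactants: 9 2-(1,3-dioxolan-2-yl)-5,6-dimethoxy-3-[(triisopropylsilyl)oxy]phenol; 10 but-3-yn-2-one
Product: 11 (3E)-4-{2-(1,3-dioxolan-2-yl)-5,6-dimethoxy-3-[(triisopropylsilyl)oxy]phenoxy}but-3-en-2-one
Conditions: DABCO (cat.), CH2Cl2, 0 °C → rt
Reagents that add atoms: none
Why: The DABCO-catalysed oxa-Michael addition of the phenol to the ynone is reversible through the β-ammonium enone and should therefore give the E β-aryloxy enone, placing O5' on the carbon that becomes C6.

Step 7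
Reactants: 11 (3E)-4-{2-(1,3-dioxolan-2-yl)-5,6-dimethoxy-3-[(triisopropylsilyl)oxy]phenoxy}but-3-en-2-one
Product: 13 (3E)-1-diazo-4-{2-(1,3-dioxolan-2-yl)-5,6-dimethoxy-3-[(triisopropylsilyl)oxy]phenoxy}but-3-en-2-one, via trifluoroacetyl diketone 12 (not isolated)
Conditions: LiN(SiMe3)2, THF, −78 °C; CF3CO2CH2CF3, −78 °C; aq. NH4Cl; then MsN3, Et3N, H2O, MeCN, rt
Reagents that add atoms: 2,2,2-trifluoroethyl trifluoroacetate, O=C(OCC(F)(F)F)C(F)(F)F (trifluoroacetyl group of 12 only); methanesulfonyl azide, CS(=O)(=O)N=[N+]=[N-]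
Why: Detrifluoroacetylative diazo transfer (kinetic lithium enolate at the methyl group, C-trifluoroacetylation to 12, diazo transfer from MsN3 with loss of the trifluoroacetyl group as its sulfonamide) is the standard route to α'-diazo enones and avoids the pyrazoline formation that acylation of diazomethane with enoyl chlorides risks.

Step 8
Reactants: 14 acetylene; 15 triisopropylsilyl trifluoromethanesulfonate
Product: 18 (triisopropylsilyloxy)acetylene [(ethynyloxy)tri(propan-2-yl)silane], via lithium acetylide 16 (not isolated), via lithium ethynolate 17 (not isolated)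
Conditions: n-BuLi, THF, −78 °C; t-BuOOLi (t-BuOOH, LiN(SiMe3)2), −78 → 0 °C; 15, −78 → 0 °C
Reagents that add atoms: n-butyllithium, [Li]CCCC (lithium of 16 and 17 only); tert-butyl hydroperoxide, CC(C)(C)OO
Why: Oxygen transfer from lithium tert-butyl peroxide to acetylide 16 should give ynolate 17, which the bulky oxophilic silyl triflate silylates on oxygen (acetylide oxidation and ynolate O-silylation), the usual entry to 1-siloxyalkynes applied here to the parent acetylide.

Step 9
Reactants: 13 (3E)-1-diazo-4-{2-(1,3-dioxolan-2-yl)-5,6-dimethoxy-3-[(triisopropylsilyl)oxy]phenoxy}but-3-en-2-one; 18 (triisopropylsilyloxy)acetylene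
Product: 23 2-{2-(1,3-dioxolan-2-yl)-5,6-dimethoxy-3-[(triisopropylsilyl)oxy]phenoxy}-5-[(triisopropylsilyl)oxy]phenol, via vinylketene 19 (not isolated), via cyclobutenone 20 (not isolated), via dienylketene 21 (not isolated), via cyclohexadienone 22 (not isolated)
Conditions: 18 (2 equiv), hν (300 nm), ClCH2CH2Cl, rt; then 80 °C
Reagents that add atoms: none
Why: Excitation of the diazo enone expels N2 and the aryloxyvinyl group migrates (Wolff rearrangement) to vinylketene 19, whose carbonyl carbon is attacked by the nucleophilic CH terminus of 18, so that [2+2] cycloaddition across the ketene C=C gives cyclobutenone 20 (C7–C8 and C8a–C4a). Reversible conrotatory four-electron opening of 20, driven at 80 °C, gives dienylketene 21, and ring A closes by thermal disrotatory six-electron electrocyclisation (C6–C7) to dienone 22, which tautomerises to phenol 23. The closest known reaction type is the Danheiser benzannulation in its photochemical diazo ketone form with trialkylsiloxyalkynes, which gives resorcinol monosilyl ethers. No stereocentre is formed. The selectivity needed is the regiochemistry of the ketene–alkyne union, which the polarisation of the ynol ether secures, so that the C8a oxygen ends up meta to C7–OH and para to the ether oxygen. The E enol ether lets the aryloxy group rotate outward in the electrocyclisation, and 300 nm light should address the diazo enone while the silyl ethers and the acetal stay untouched.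

Step 10
Reactants: 23 2-{2-(1,3-dioxolan-2-yl)-5,6-dimethoxy-3-[(triisopropylsilyl)oxy]phenoxy}-5-[(triisopropylsilyl)oxy]phenol
Product: 25 2-(2,4-dihydroxyphenoxy)-6-hydroxy-3,4-dimethoxybenzaldehyde, via acetal triol 24 (not isolated)
Conditions: Bu4NF, THF, 0 °C; then 1 M aq. HCl, rt (under Ar)
Reagents that add atoms: water, O
Why: Fluoride-mediated desilylation of both aryl silyl ethers to 24 followed by acid hydrolysis of the electron-rich benzylic acetal should release in one operation the resorcinol of ring A, the C8a' hydroxyl and the C4a' aldehyde.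

Step 11
Reactants: 25 2-(2,4-dihydroxyphenoxy)-6-hydroxy-3,4-dimethoxybenzaldehyde; 26 ethyl 2-(triphenyl-λ5-phosphanylidene)acetate
Product: 29 5-(2,4-dihydroxyphenoxy)-6,7-dimethoxy-2H-chromen-2-one, via E cinnamate 27 (not isolated), via Z cinnamate 28 (not isolated)
Conditions: 26, PhNEt2, reflux
Reagents that add atoms: none
Why: Wittig olefination with the stabilised ylide at high temperature should give cinnamates 27 and 28 that equilibrate thermally, and the Z isomer lactonises onto the C8a' hydroxyl (the only hydroxyl ortho to the acrylate), closing pyranone B as in the classical salicylaldehyde-to-coumarin synthesis.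

Step 12
Reactants: 29 5-(2,4-dihydroxyphenoxy)-6,7-dimethoxy-2H-chromen-2-one; 30 ethyl propiolate
Product: 32 6-[(6,7-dimethoxy-2-oxo-2H-chromen-5-yl)oxy]-7-hydroxy-2H-chromen-2-one, via Z cinnamate 31 (not isolated)
Conditions: 30, ZnCl2, dioxane, 100 °C
Reagents that add atoms: none
Why: In this Pechmann-type annulation ZnCl2-activated ethyl propiolate should alkylate the resorcinol ring at C4a (para to C7–OH and ortho to C8a–OH, whereas C8 is flanked by both hydroxyls and the coumarin ring B is deactivated), and Z cinnamate 31 lactonises onto C8a–OH to close pyranone A.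

Step 13
Reactants: 32 6-[(6,7-dimethoxy-2-oxo-2H-chromen-5-yl)oxy]-7-hydroxy-2H-chromen-2-one
Product: 33 6-[(6,7-dihydroxy-2-oxo-2H-chromen-5-yl)oxy]-7-hydroxy-2H-chromen-2-one (CNP0197949.0)
Conditions: BBr3, CH2Cl2, −78 °C → rt; then H2O
Reagents that add atoms: none
Why: BBr3 demethylation (bromide attack on the methyl group of the aryl methyl ether–borane complex) should free the 6',7'-catechol while the lactones, the diaryl ether and the free phenol are inert.

Compound list
1 | 5-bromoveratraldehyde (3-bromo-4,5-dimethoxybenzaldehyde) | COc1cc(C=O)cc(Br)c1OC | starting material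
2 | 3-bromo-4,5-dimethoxyphenyl formate | O=COc1cc(Br)c(OC)c(OC)c1 | intermediate
3 | 3-bromo-4,5-dimethoxyphenol | Oc1cc(Br)c(OC)c(OC)c1 | intermediate
4 | (3-bromo-4,5-dimethoxyphenoxy)tri(propan-2-yl)silane | COc1cc(O[Si](C(C)C)(C(C)C)C(C)C)cc(Br)c1OC | intermediate
5 | {2,3-dimethoxy-5-[(triisopropylsilyl)oxy]phenyl}lithium | [Li]c1cc(O[Si](C(C)C)(C(C)C)C(C)C)cc(OC)c1OC | intermediate
6 | dimethyl {2,3-dimethoxy-5-[(triisopropylsilyl)oxy]phenyl}boronate | COB(OC)c1cc(O[Si](C(C)C)(C(C)C)C(C)C)cc(OC)c1OC | intermediate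
7 | 2,3-dimethoxy-5-[(triisopropylsilyl)oxy]phenol | Oc1cc(O[Si](C(C)C)(C(C)C)C(C)C)cc(OC)c1OC | intermediate
8 | 2-hydroxy-3,4-dimethoxy-6-[(triisopropylsilyl)oxy]benzaldehyde | O=Cc1c(O)c(OC)c(OC)cc1O[Si](C(C)C)(C(C)C)C(C)C | intermediate
9 | 2-(1,3-dioxolan-2-yl)-5,6-dimethoxy-3-[(triisopropylsilyl)oxy]phenol | Oc1c(OC)c(OC)cc(O[Si](C(C)C)(C(C)C)C(C)C)c1C1OCCO1 | intermediate
10 | but-3-yn-2-one | CC(=O)C#C | starting material
11 | (3E)-4-{2-(1,3-dioxolan-2-yl)-5,6-dimethoxy-3-[(triisopropylsilyl)oxy]phenoxy}but-3-en-2-one | CC(=O)/C=C/Oc1c(OC)c(OC)cc(O[Si](C(C)C)(C(C)C)C(C)C)c1C1OCCO1 | intermediate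
12 | (5E)-6-{2-(1,3-dioxolan-2-yl)-5,6-dimethoxy-3-[(triisopropylsilyl)oxy]phenoxy}-1,1,1-trifluorohex-5-ene-2,4-dione | O=C(CC(=O)/C=C/Oc1c(OC)c(OC)cc(O[Si](C(C)C)(C(C)C)C(C)C)c1C1OCCO1)C(F)(F)F | intermediate
13 | (3E)-1-diazo-4-{2-(1,3-dioxolan-2-yl)-5,6-dimethoxy-3-[(triisopropylsilyl)oxy]phenoxy}but-3-en-2-one | [N-]=[N+]=CC(=O)/C=C/Oc1c(OC)c(OC)cc(O[Si](C(C)C)(C(C)C)C(C)C)c1C1OCCO1 | intermediate
14 | acetylene (ethyne) | C#C | starting material
15 | triisopropylsilyl trifluoromethanesulfonate | CC(C)[Si](C(C)C)(C(C)C)OS(=O)(=O)C(F)(F)F | starting material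
16 | lithium acetylide (ethynyllithium) | [Li]C#C | intermediate
17 | lithium ethynolate | [Li]OC#C | intermediate
18 | (triisopropylsilyloxy)acetylene [(ethynyloxy)tri(propan-2-yl)silane] | C#CO[Si](C(C)C)(C(C)C)C(C)C | intermediate
19 | (3E)-4-{2-(1,3-dioxolan-2-yl)-5,6-dimethoxy-3-[(triisopropylsilyl)oxy]phenoxy}buta-1,3-dien-1-one | O=C=C/C=C/Oc1c(OC)c(OC)cc(O[Si](C(C)C)(C(C)C)C(C)C)c1C1OCCO1 | intermediate
20 | 4-[(E)-2-{2-(1,3-dioxolan-2-yl)-5,6-dimethoxy-3-[(triisopropylsilyl)oxy]phenoxy}ethenyl]-3-[(triisopropylsilyl)oxy]cyclobut-2-en-1-one (racemic) | O=C1C=C(O[Si](C(C)C)(C(C)C)C(C)C)C1/C=C/Oc1c(OC)c(OC)cc(O[Si](C(C)C)(C(C)C)C(C)C)c1C1OCCO1 | intermediate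
21 | (3E,5E)-6-{2-(1,3-dioxolan-2-yl)-5,6-dimethoxy-3-[(triisopropylsilyl)oxy]phenoxy}-3-[(triisopropylsilyl)oxy]hexa-1,3,5-trien-1-one | O=C=C/C(O[Si](C(C)C)(C(C)C)C(C)C)=C\C=C\Oc1c(OC)c(OC)cc(O[Si](C(C)C)(C(C)C)C(C)C)c1C1OCCO1 | intermediate
22 | 6-{2-(1,3-dioxolan-2-yl)-5,6-dimethoxy-3-[(triisopropylsilyl)oxy]phenoxy}-3-[(triisopropylsilyl)oxy]cyclohexa-2,4-dien-1-one (racemic) | O=C1C=C(O[Si](C(C)C)(C(C)C)C(C)C)C=CC1Oc1c(OC)c(OC)cc(O[Si](C(C)C)(C(C)C)C(C)C)c1C1OCCO1 | intermediate
23 | 2-{2-(1,3-dioxolan-2-yl)-5,6-dimethoxy-3-[(triisopropylsilyl)oxy]phenoxy}-5-[(triisopropylsilyl)oxy]phenol | Oc1cc(O[Si](C(C)C)(C(C)C)C(C)C)ccc1Oc1c(OC)c(OC)cc(O[Si](C(C)C)(C(C)C)C(C)C)c1C1OCCO1 | intermediate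
24 | 4-[2-(1,3-dioxolan-2-yl)-3-hydroxy-5,6-dimethoxyphenoxy]benzene-1,3-diol | Oc1ccc(Oc2c(OC)c(OC)cc(O)c2C2OCCO2)c(O)c1 | intermediate
25 | 2-(2,4-dihydroxyphenoxy)-6-hydroxy-3,4-dimethoxybenzaldehyde | O=Cc1c(O)cc(OC)c(OC)c1Oc1ccc(O)cc1O | intermediate
26 | ethyl 2-(triphenyl-λ5-phosphanylidene)acetate | CCOC(=O)C=P(c1ccccc1)(c1ccccc1)c1ccccc1 | starting material
27 | ethyl (2E)-3-[2-(2,4-dihydroxyphenoxy)-6-hydroxy-3,4-dimethoxyphenyl]prop-2-enoate | CCOC(=O)/C=C/c1c(O)cc(OC)c(OC)c1Oc1ccc(O)cc1O | intermediate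
28 | ethyl (2Z)-3-[2-(2,4-dihydroxyphenoxy)-6-hydroxy-3,4-dimethoxyphenyl]prop-2-enoate | CCOC(=O)/C=C\c1c(O)cc(OC)c(OC)c1Oc1ccc(O)cc1O | intermediate
29 | 5-(2,4-dihydroxyphenoxy)-6,7-dimethoxy-2H-chromen-2-one | O=c1ccc2c(Oc3ccc(O)cc3O)c(OC)c(OC)cc2o1 | intermediate
30 | ethyl propiolate (ethyl prop-2-ynoate) | CCOC(=O)C#C | starting material
31 | ethyl (2Z)-3-{5-[(6,7-dimethoxy-2-oxo-2H-chromen-5-yl)oxy]-2,4-dihydroxyphenyl}prop-2-enoate | CCOC(=O)/C=C\c1cc(Oc2c(OC)c(OC)cc3oc(=O)ccc23)c(O)cc1O | intermediate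
32 | 6-[(6,7-dimethoxy-2-oxo-2H-chromen-5-yl)oxy]-7-hydroxy-2H-chromen-2-one | O=c1ccc2cc(Oc3c(OC)c(OC)cc4oc(=O)ccc34)c(O)cc2o1 | intermediate
33 | 6-[(6,7-dihydroxy-2-oxo-2H-chromen-5-yl)oxy]-7-hydroxy-2H-chromen-2-one (CNP0197949.0) | O=c1ccc2cc(Oc3c(O)c(O)cc4oc(=O)ccc34)c(O)cc2o1 | target

Total step count: 13 (12 in the main line plus the one-step preparation of alkyne 18).
Longest linear sequence: 12 steps (steps 1–7 and 9–13).

Steps most likely to fail

Step 9. After loss of nitrogen the aryloxyvinylketene may be consumed by paths other than the union with the alkyne (reversible closure to a cyclobutenone, oligomerisation, acylation of phenol already formed), or the Wolff rearrangement may stall because ring B takes part of the light. The fallback leaves the route at 9 and returns at 25, making the diaryl ether by C–O cross-coupling instead of by building ring A. Commercial 4-bromoresorcinol (Oc1ccc(Br)c(O)c1) would be dibenzylated (BnBr, K2CO3, acetone) to 2,4-bis(benzyloxy)-1-bromobenzene F1. F1 and phenol 9 would be coupled (Pd(OAc)2, t-BuXPhos, K3PO4, toluene, 100 °C) to {3-[2,4-bis(benzyloxy)phenoxy]-2-(1,3-dioxolan-2-yl)-4,5-dimethoxyphenoxy}tri(propan-2-yl)silane F2. Hydrogenolysis (H2, Pd/C, EtOAc) should give 4-{2-(1,3-dioxolan-2-yl)-5,6-dimethoxy-3-[(triisopropylsilyl)oxy]phenoxy}benzene-1,3-diol F3, which under the conditions of step 10 passes through 24 to 25.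

Step 8. The monolithium acetylide may disproportionate to Li2C2 before oxygen transfer, the unhindered ynolate may be silylated on carbon, and the small acid-sensitive product may be lost on isolation. The fallback leaves the route at 13 and returns at 33. Commercial ethoxyacetylene (C#COCC) would replace 18 under the conditions of step 9 and should give 2-{2-(1,3-dioxolan-2-yl)-5,6-dimethoxy-3-[(triisopropylsilyl)oxy]phenoxy}-5-ethoxyphenol F4. The conditions of step 10 would then give 2-(4-ethoxy-2-hydroxyphenoxy)-6-hydroxy-3,4-dimethoxybenzaldehyde F5, and those of step 11 would give 5-(4-ethoxy-2-hydroxyphenoxy)-6,7-dimethoxy-2H-chromen-2-one F6. BBr3 (CH2Cl2, −78 °C → rt) would now cleave the ethyl and both methyl ethers to 5-(2,4-dihydroxyphenoxy)-6,7-dihydroxy-2H-chromen-2-one F7. The propiolate annulation of step 12 (30, ZnCl2, dioxane, 100 °C) on the resorcinol ring of F7 would then close pyranone A last and give 33.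

Step 7. The lithium diketonate of 12 or its enol may add back onto the β-aryloxy enone and expel the phenoxide (4-pyranone formation), or the acetal may be hydrolysed during the quench. The fallback leaves the route at 9 and returns at 13, reaching the diazo ketone by acylation of diazomethane. DABCO-catalysed addition of 9 to ethyl propiolate 30 should give ethyl (2E)-3-{2-(1,3-dioxolan-2-yl)-5,6-dimethoxy-3-[(triisopropylsilyl)oxy]phenoxy}prop-2-enoate F8. Me3SnOH (ClCH2CH2Cl, 70 °C) would hydrolyse it under neutral conditions to (2E)-3-{2-(1,3-dioxolan-2-yl)-5,6-dimethoxy-3-[(triisopropylsilyl)oxy]phenoxy}prop-2-enoic acid F9. i-BuOCOCl and N-methylmorpholine (THF, −15 °C) would give (2E)-3-{2-(1,3-dioxolan-2-yl)-5,6-dimethoxy-3-[(triisopropylsilyl)oxy]phenoxy}prop-2-enoic 2-methylpropyl carbonic anhydride F10, which should acylate diazomethane (Et2O, 0 °C) to give 13.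

Further compounds
F1 | step 9 | 2,4-bis(benzyloxy)-1-bromobenzene | Brc1ccc(OCc2ccccc2)cc1OCc1ccccc1
F2 | step 9 | {3-[2,4-bis(benzyloxy)phenoxy]-2-(1,3-dioxolan-2-yl)-4,5-dimethoxyphenoxy}tri(propan-2-yl)silane | C(c1ccccc1)Oc1ccc(Oc2c(OC)c(OC)cc(O[Si](C(C)C)(C(C)C)C(C)C)c2C2OCCO2)c(OCc2ccccc2)c1
F3 | step 9 | 4-{2-(1,3-dioxolan-2-yl)-5,6-dimethoxy-3-[(triisopropylsilyl)oxy]phenoxy}benzene-1,3-diol | Oc1ccc(Oc2c(OC)c(OC)cc(O[Si](C(C)C)(C(C)C)C(C)C)c2C2OCCO2)c(O)c1
F4 | step 8 | 2-{2-(1,3-dioxolan-2-yl)-5,6-dimethoxy-3-[(triisopropylsilyl)oxy]phenoxy}-5-ethoxyphenol | CCOc1ccc(Oc2c(OC)c(OC)cc(O[Si](C(C)C)(C(C)C)C(C)C)c2C2OCCO2)c(O)c1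
F5 | step 8 | 2-(4-ethoxy-2-hydroxyphenoxy)-6-hydroxy-3,4-dimethoxybenzaldehyde | CCOc1ccc(Oc2c(OC)c(OC)cc(O)c2C=O)c(O)c1
F6 | step 8 | 5-(4-ethoxy-2-hydroxyphenoxy)-6,7-dimethoxy-2H-chromen-2-one | CCOc1ccc(Oc2c(OC)c(OC)cc3oc(=O)ccc23)c(O)c1
F7 | step 8 | 5-(2,4-dihydroxyphenoxy)-6,7-dihydroxy-2H-chromen-2-one | Oc1ccc(Oc2c(O)c(O)cc3oc(=O)ccc23)c(O)c1
F8 | step 7 | ethyl (2E)-3-{2-(1,3-dioxolan-2-yl)-5,6-dimethoxy-3-[(triisopropylsilyl)oxy]phenoxy}prop-2-enoate | CCOC(=O)/C=C/Oc1c(OC)c(OC)cc(O[Si](C(C)C)(C(C)C)C(C)C)c1C1OCCO1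
F9 | step 7 | (2E)-3-{2-(1,3-dioxolan-2-yl)-5,6-dimethoxy-3-[(triisopropylsilyl)oxy]phenoxy}prop-2-enoic acid | OC(=O)/C=C/Oc1c(OC)c(OC)cc(O[Si](C(C)C)(C(C)C)C(C)C)c1C1OCCO1
F10 | step 7 | (2E)-3-{2-(1,3-dioxolan-2-yl)-5,6-dimethoxy-3-[(triisopropylsilyl)oxy]phenoxy}prop-2-enoic 2-methylpropyl carbonic anhydride | CC(C)COC(=O)OC(=O)/C=C/Oc1c(OC)c(OC)cc(O[Si](C(C)C)(C(C)C)C(C)C)c1C1OCCO1
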